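The numbers in the tables were generated by integration from invented constants; the scatter is artificial.

The slowness of Thursday's first 2.0 min is where your question sits, and your hunch is that the catalyst stops counting once some target exists. That stretch is the one to watch, and here is my quick answer.

| flask | substrate | reagent | catalyst | time |
|---|---|---|---|---|
| Thursday's | 0.120 M | 0.132 M | 0.00600 M |  |
| Friday's | 0.240 M | 0.132 M | 0.00600 M |  |
| Sunday's | 0.120 M | 0.132 M | 0.00900 M |  |
| Tuesday's | 0.120 M | 0.132 M | 0.00600 M | 11 min |

- Thursday's run (time / min: [target] / M): 0.18: 3 × 10⁻⁴; 0.39: 0; 0.88: 0; 2.0: 0.0107; 4.4: 0.0629
- Friday's run (time / min: [target] / M): 0.18: 0; 0.39: 6 × 10⁻⁴; 0.88: 0.0040; 2.0: 0.0482; 4.4: 0.1272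
- Sunday's run (time / min: [target] / M): 0.18: 0.0017; 0.39: 0.0020; 0.88: 0.0053; 2.0: 0.0133; 4.4: 0.0660

(standard deviation of a reading: 0.001 M)

- the exponent of [substrate] in the starting rate at the charge of the Thursday's run (at the point where two percent of the substrate have become target) (one fixed amount of target, the same in the runs compared)
- the exponent of [catalyst] in the starting rate at the charge of the Thursday's run (at the point where two percent of the substrate have become target)
- target in the Tuesday's run at 11 min, as a share of the substrate charged

- Overall: substrate + reagent -> target, with catalyst as catalyst.
- Constant volume, constant temperature.
- The analysis sees a species whether free or bound.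
- "The second partner" is reagent.
- An order is taken over about fifteen percent of the charge, up and down.

I follow one substrate molecule at the moment it turns, with target at two percent of Thursday's charge. As I read the runs, it has two ways to go: through the catalyst, or through target (autocatalysis). Its chance of taking the second way is the target's share of the rate, and I read it from Thursday's run.

Between 2.0 min and 4.4 min the turned fraction climbs from 8.92 % to 52.4 %, so target grows by 0.738 min⁻¹. I take that growth to scale with the fractions of substrate and reagent left. Scaled from the middle of that stretch back to the two-percent point, it becomes 1.42 min⁻¹.

The mean pace over the first 2.0 min is 0.0446 min⁻¹ of the charge, my stand-in for the whole rate there. That reading carries a scatter of 9.35 %. The share is therefore 63.7 %.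

An apparent order is the mean of the two routes' orders, weighted by their shares. I take the target route to have order one in substrate and none in catalyst. If the catalyst route is first order in catalyst, my estimate of the catalyst order is 0.363. If that route's own substrate order lies between none and one, my estimate of the substrate order lies between 0.637 and one. So by this estimate the catalyst still counts at the two-percent point of Thursday's run.

The forecast gives 1.2 (0.7 to 2) for substrate, 0.6 (0 to 1.5) for catalyst and 92 % (80 % to 99 %) for Tuesday's run at 11 min. It calls its orders “poorly defined because the early readings sit close to the noise”. Its catalyst order stands higher than mine, and its substrate order stands above my upper end of one. I have no figure of my own for Tuesday's run and take the forecast's.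

The flask gives a substrate order of 0.77, a catalyst order of 0.28 and 92.6 % for Tuesday's run at 11 min.

    catalyst + substrate → catalyst-substrate complex (15.66 L mol⁻¹ min⁻¹)
    catalyst-substrate complex + reagent → target + catalyst (51.96 L mol⁻¹ min⁻¹)
    catalyst + substrate ⇌ idle catalyst-substrate complex, settled at all times (55.10 L mol⁻¹)
    substrate + reagent + target → 2 target (87.60 L² mol⁻² min⁻¹)

The target step pulls the catalyst order down: with that step taken away, Thursday's flask shows 0.99 instead of 0.28. At the two-percent point the step carries 71.6 % of Thursday's rate, and the remaining share times 0.99 gives 0.281. Friday's run, with twice the substrate and the same amount of target, carries 82.7 % of its rate by that step.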